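## Structural features

The target is a ten-membered carbocycle carrying a Z trisubstituted olefin (C1=C10, methyl on C10), a cis trisubstituted oxirane at C4–C5 (methyl on C4), a free secondary hydroxyl at C6, an isopropyl group at C7 (methine C11) and a 3,4,5-trimethoxybenzoate at C8. The five stereocentres C4–C8 are contiguous (4R,5S,6R,7S,8R). O6, the C7 branch and O8 lie on one face of the ring, and the oxirane oxygen lies on the face opposite to O6 (threo epoxy alcohol). Fragile elements are the 2,3-epoxy alcohol (Payne rearrangement under base, transannular opening by C1=C10 under acid), the aryl ester (it can migrate to the cis O6 under base), and the Z,Z-1,5-diene of the deoxy stage. The real difficulty is twofold: closing a ten-membered ring, and building the all-cis C6–C8 triad next to an oxirane of defined face. The C6 carbinol next to the branched C7 is the hydroxyl/isopropenyl pair that a [2,3]-Wittig shift leaves behind, so C6–C7 can be made inside a thirteen-membered diallyl ether in which C6 and C12 (the allylic CH2 on C11) are joined through oxygen. The oxirane maps onto the Z olefin C4=C5 that stabilises the carbanion in that shift, and the C6 hydroxyl created by the shift is the handle for its epoxidation.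

## Logic of the disconnections

31 to 30. The C4–O and C5–O bonds of the oxirane are cut, leaving the Z olefin C4=C5 beside the C6 hydroxyl. The oxirane is the most fragile group, so it comes last; the cut removes two stereocentres and leaves an allylic alcohol that can direct the oxidant. The forward step must touch C4=C5 and not C1=C10, and must deliver oxygen to the face of C4=C5 on which O6 sits when H6 lies in the olefin plane.

30 to 29, then 27 and 28. The benzylic C–O bond of a temporary 4-methoxybenzyl ether on O6 is cut, then the alkyl C8–O bond of the ester, with inversion at C8. The alkyl side is chosen because the ring contraction is expected to place O8 trans to the C7 branch, whereas 31 needs it cis; joining 27 and 28 with inversion corrects C8 and brings in the base-labile aryl ester after all strongly basic steps. The demand is an SN2 displacement at a ring carbinol flanked by the branched C7, with O6 masked meanwhile.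

27 to 26, 25 and 24. The O8–Si and O6–benzyl bonds are cut and the two hydrogens on C11/C12 are removed, so that the isopropyl group returns to the isopropenyl group that a sigmatropic shift delivers. Hydrogenation must precede any regeneration of an alkoxide at O6, because C4=C5–C6(O)–C7–C11=C12 is an oxy-Cope array. The demand is hydrogenation of the 1,1-disubstituted olefin in the presence of two trisubstituted ring olefins.

24 to 21. C6–C7 is cut and O–C12 reconnected: the ten-membered carbocycle becomes a thirteen-membered all-Z diallyl ether with C8 as its only stereocentre. The medium ring and two stereocentres (C6, C7) are traded for an unstrained macrocyclic ether. The forward step needs lithiation at C6 and not C12, [2,3] over [1,2] shift, Z geometry at C7=C11 for the cis C6/C7 pair, and attack on the face of C7 anti to O8. For the last reason 21 carries the (8S) configuration, epimeric to 31 at C8.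

21 to 20, 19 and 18. The O–C6 ether bond is cut (alkoxide on O12, chloride on C6). A primary allylic chloride whose SN2′ terminus C4 is fully substituted reacts by SN2, and the O12 alkoxide can be released under neutral oxidative conditions. The forward step needs high dilution and a silyl group on O8 that does not migrate to the neighbouring alkoxide.

18 to 12 and 15. The C3–C4 bond between sp3 and sp2 carbon is cut, giving a fragment with the C8 stereocentre and a four-carbon Z iodoalkenol. The coupling must keep the olefin geometry and tolerate the free hydroxyl.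

12 to 11, 10 and 9, then 4 and 8. The C3 iodide is traced to the alcohol and the ester, the O8–Si bond is removed, and the C7–C8 bond is cut to an aldehyde and a Z alkenyl iodide. C8 becomes the single stereocentre to be set by a chiral ligand, and the Z geometry of C7=C11 is stored in the iodide. The addition must be non-basic (skipped enal), aldehyde-selective and face-selective.

4 to 2 and 1. C3 and C8 are reconnected as a ring double bond. The six-membered ring guarantees that C9 and C2 are cis on C10=C1. The forward cleavage must hit only the enol ether double bond.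

8 to 7 and 5; 15 to 13. The C11–CH3 and C7–I bonds of 7, and the C4–I bond of 15, are cut back to alkynols. Chelate-controlled anti carbometalation and trans hydroalumination fix both Z geometries; the demand is regiocontrol through the alkoxide.

## Other disconnections considered

Alternative 1: The C4–C5 bond and the C4–O bond of the oxirane are cut, leading to the open-chain C5 aldehyde A1 with a diphenylsulfonium group on C4, O6 as its 4-methoxybenzyl ether and the ester already on C8. Forward, LiN(SiMe3)2 would form the ylide, which adds to C5 and closes the ten-membered ring; the alkoxide then expels diphenyl sulfide to give A2, one oxidative deprotection from 31.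
- In favour: ring and oxirane arise in one operation, no olefin has to be epoxidised selectively (better than the chosen plan on this point), and the endgame is shorter.
- Against: the ten-membered ring is closed directly, against strain and oligomerisation. Nothing controls the relative or absolute configuration at C4/C5. The α-alkoxy aldehyde can epimerise at C6. The secondary sulfonium centre has β-hydrogens, so elimination competes with ylide formation. The base meets an aryl ester.
- Comparison: the chosen plan closes the ring through an unstrained ether and a concerted shift, and takes the cis oxirane from a Z olefin of fixed geometry, so it is the more reliable on mechanism and stereocontrol. Alternative 1 is better on step count after ring closure.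

Alternative 2: C5–C6 is cut, giving the open-chain C6 aldehyde A3 with a Z alkenyl iodide at C5 and the ester on C8. Forward, divalent chromium (CrCl2) with catalytic NiCl2 would form the alkenylchromium species with retention of geometry and add it to C6, giving the dienol A4, which is the same compound as 30.
- In favour: A4 is reached with the ester in place, so the protecting-group changes and the inversion at C8 of the chosen plan are avoided (clearly better step economy in the endgame). The coupling tolerates the ester and needs no strong base.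
- Against: C6 is created during ring closure under control only of the C7 stereocentre and the ring conformation. The aldehyde A3 is α-branched and β-acyloxylated, so epimerisation at C7 and loss of the benzoate threaten. The ten-membered ring is again closed directly.
- Comparison: both plans finish with the same epoxidation of the same compound and are equal there. The chosen plan sets C6/C7 by olefin geometry in a concerted step, which is the stronger stereochemical argument.

Alternative 3: C7–C8 is cut, giving the open-chain C8 aldehyde A5 with a tributylstannyl group on C12 and a silyl ether on O6. Forward, BF3·OEt2 would activate the aldehyde and the γ-carbon C7 of the allylstannane would attack it through an open transition state, giving A6.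
- In favour: it builds the same ring, bond and number of stereocentres as the chosen plan (equal). It is stereoconvergent in the stannane geometry, needs no strong base and has no question of which allylic position is lithiated (better). It leaves the free hydroxyl on C8, the oxygen that must be acylated, so no inversion is needed (better).
- Against: direct ten-membered ring closure; a Lewis acid acting on a β,γ-unsaturated aldehyde and an acid-sensitive diene; C7 and C8 both have to be controlled from the C6 stereocentre.
- Comparison: the mechanisms differ (cationic open transition state against a concerted anionic shift) and the step counts are similar. The chosen plan's advantage is that ring closure (easy ether formation) and C–C bond formation are separated.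

Key step: step 14

Remark: ring atoms are numbered C1–C10 as in the target (C11 isopropyl methine, C12 its former allylic CH2). A silyloxy group on C8 is taken to lie anti to the carbanion attacking C7, with H8 in the olefin plane, which puts the new C6–C7 bond trans to O8; the ether is therefore built as the (8S) epimer and C8 is inverted when the ester is made.

Step 1
Reactants: 1 4-methylanisole
Product: 2 1-methoxy-4-methylcyclohexa-1,4-diene
Conditions: Li, NH3 (l), THF, t-BuOH, −78 to −33 °C
Reagents that add atoms: none
Why: Birch reduction of an electron-rich arene gives the unconjugated 1,4-diene with methoxy and methyl on the remaining double bonds.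

Step 2
Reactants: 2 1-methoxy-4-methylcyclohexa-1,4-diene
Product: 4 methyl (3Z)-4-methyl-6-oxohex-3-enoate, via methoxy hydroperoxide 3 (not isolated)
Conditions: O3 (1 equiv), CH2Cl2–MeOH, −78 °C; then Me2S, −78 °C to rt
Reagents that add atoms: ozone, [O-][O+]=O
Why: Ozonolysis attacks the electron-rich enol ether double bond far faster than the trialkyl olefin; in methanol it gives the ester carbon (C3) and hydroperoxide 3 at C8, which Me2S reduces to the aldehyde. The ring origin fixes C9 and C2 cis on C10=C1.

Step 3
Reactants: 5 prop-2-yn-1-ol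
Product: 7 (2Z)-3-iodo-2-methylprop-2-en-1-ol, via alkenylmagnesium alkoxide 6 (not isolated)
Conditions: MeMgBr (3 equiv), CuI (10 mol %), Et2O–THF, −10 °C to rt; then I2, −78 to 0 °C
Reagents that add atoms: methylmagnesium bromide, C[Mg]Br; iodine, II
Why: Copper-catalysed anti carbomagnesiation of the propargylic alkoxide puts methyl on the internal carbon and magnesium on the terminal carbon in a five-membered chelate; iodinolysis with retention gives the Z iodide (iodine cis to CH2OH).

Step 4
Reactants: 7 (2Z)-3-iodo-2-methylprop-2-en-1-ol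
Product: 8 (Z)-1-iodo-3-[(4-methoxybenzyl)oxy]-2-methylprop-1-ene
Conditions: NaH, 4-methoxybenzyl chloride, Bu4NI (cat.), THF–DMF, 0 °C to rt
Reagents that add atoms: 4-methoxybenzyl chloride, COc1ccc(CCl)cc1
Why: Williamson etherification; the 4-methoxybenzyl group survives the organometallic steps and is later removed oxidatively beside a silyl ether and an allylic chloride.

Step 5
Reactants: 4 methyl (3Z)-4-methyl-6-oxohex-3-enoate; 8 (Z)-1-iodo-3-[(4-methoxybenzyl)oxy]-2-methylprop-1-ene
Product: 9 methyl (3Z,6S,7Z)-6-hydroxy-9-[(4-methoxybenzyl)oxy]-4,8-dimethylnona-3,7-dienoate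
Conditions: CrCl2, chiral sulfonamide–oxazoline ligand, Et3N, NiCl2 (cat.), THF, rt
Reagents that add atoms: none
Why: Nozaki–Hiyama–Kishi coupling: the alkenylchromium species forms with retention of the Z geometry and adds only to the aldehyde, without base, so the ester and the skipped olefin are untouched. The chiral ligand on chromium controls the carbonyl face; the antipode is chosen to give the (S) carbinol at C8, to be confirmed by derivatisation with a chiral acid.

Step 6
Reactants: 9 methyl (3Z,6S,7Z)-6-hydroxy-9-[(4-methoxybenzyl)oxy]-4,8-dimethylnona-3,7-dienoate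
Product: 10 methyl (3Z,6S,7Z)-9-[(4-methoxybenzyl)oxy]-4,8-dimethyl-6-[(triisopropylsilyl)oxy]nona-3,7-dienoate
Conditions: i-Pr3SiOTf, 2,6-lutidine, CH2Cl2, −78 to 0 °C
Reagents that add atoms: triisopropylsilyl trifluoromethanesulfonate, CC(C)[Si](C(C)C)(C(C)C)OS(=O)(=O)C(F)(F)F
Why: Silylation of a secondary alcohol with a silyl triflate; the triisopropylsilyl group is chosen because it resists migration to a neighbouring alkoxide, withstands alkyllithium reagents and is bulky next to C7 and C12.

Step 7
Reactants: 10 methyl (3Z,6S,7Z)-9-[(4-methoxybenzyl)oxy]-4,8-dimethyl-6-[(triisopropylsilyl)oxy]nona-3,7-dienoate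
Product: 11 (3Z,6S,7Z)-9-[(4-methoxybenzyl)oxy]-4,8-dimethyl-6-[(triisopropylsilyl)oxy]nona-3,7-dien-1-ol
Conditions: i-Bu2AlH, CH2Cl2, −78 to 0 °C
Reagents that add atoms: none
Why: Hydride reduction of the ester to the primary alcohol (C3); ethers and olefins are inert.

Step 8
Reactants: 11 (3Z,6S,7Z)-9-[(4-methoxybenzyl)oxy]-4,8-dimethyl-6-[(triisopropylsilyl)oxy]nona-3,7-dien-1-ol
Product: 12 (3Z,6S,7Z)-1-iodo-9-[(4-methoxybenzyl)oxy]-4,8-dimethyl-6-[(triisopropylsilyl)oxy]nona-3,7-diene
Conditions: I2, PPh3, imidazole, CH2Cl2, 0 °C
Reagents that add atoms: iodine, II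
Why: Appel-type iodination of a primary alcohol by SN2 displacement of the oxyphosphonium group; no allylic position is involved.

Step 9
Reactants: 13 but-2-yn-1-ol
Product: 15 (2Z)-3-iodobut-2-en-1-ol, via cyclic alkenylalanate 14 (not isolated)
Conditions: NaAlH2(OCH2CH2OMe)2, THF, 0 °C to rt; then I2, −78 °C to rt
Reagents that add atoms: iodine, II
Why: Alkoxide-directed trans hydroalumination places aluminium on the distal alkyne carbon (C4) in a five-membered alanate; iodinolysis with retention gives the Z iodide (iodine cis to CH2OH).

Step 10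
Reactants: 12 (3Z,6S,7Z)-1-iodo-9-[(4-methoxybenzyl)oxy]-4,8-dimethyl-6-[(triisopropylsilyl)oxy]nona-3,7-diene; 15 (2Z)-3-iodobut-2-en-1-ol
Product: 18 (2Z,6Z,9S,10Z)-12-[(4-methoxybenzyl)oxy]-3,7,11-trimethyl-9-[(triisopropylsilyl)oxy]dodeca-2,6,10-trien-1-ol, via alkyllithium 16 (not isolated), via lithium borate 17 (not isolated)
Conditions: t-BuLi (2.1 equiv), Et2O, −78 °C; 9-MeO-9-BBN, THF, −78 °C to rt; then 15, PdCl2(dppf), AsPh3, K3PO4 (aq), DMF, rt
Reagents that add atoms: none
Why: B-alkyl Suzuki–Miyaura coupling, the boron counterpart of the alkylzinc coupling: iodine–lithium exchange and capture by the methoxyborane give borate 17, which transfers the primary alkyl group to palladium. The alkenyl iodide couples with retention of the Z geometry, and its free hydroxyl is tolerated under the aqueous basic conditions.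

Step 11
Reactants: 18 (2Z,6Z,9S,10Z)-12-[(4-methoxybenzyl)oxy]-3,7,11-trimethyl-9-[(triisopropylsilyl)oxy]dodeca-2,6,10-trien-1-ol
Product: 19 (2Z,6Z,9S,10Z)-1-chloro-12-[(4-methoxybenzyl)oxy]-3,7,11-trimethyl-9-[(triisopropylsilyl)oxy]dodeca-2,6,10-triene
Conditions: MeSO2Cl, 2,4,6-collidine, LiCl, DMF, 0 °C
Reagents that add atoms: lithium chloride, [Li+].[Cl-]
Why: Mesylation and in situ chloride displacement convert a primary allylic alcohol into the chloride without allylic transposition or Z/E isomerisation, as known for nerol-type alcohols.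

Step 12
Reactants: 19 (2Z,6Z,9S,10Z)-1-chloro-12-[(4-methoxybenzyl)oxy]-3,7,11-trimethyl-9-[(triisopropylsilyl)oxy]dodeca-2,6,10-triene
Product: 20 (2Z,4S,6Z,10Z)-12-chloro-2,6,10-trimethyl-4-[(triisopropylsilyl)oxy]dodeca-2,6,10-trien-1-ol
Conditions: DDQ, CH2Cl2–pH 7 buffer, 0 °C
Reagents that add atoms: none
Why: Oxidative cleavage of the 4-methoxybenzyl ether under buffered neutral conditions frees O12; the silyl ether, the allylic chloride and the trisubstituted olefins are not affected.

Step 13
Reactants: 20 (2Z,4S,6Z,10Z)-12-chloro-2,6,10-trimethyl-4-[(triisopropylsilyl)oxy]dodeca-2,6,10-trien-1-ol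
Product: 21 (3Z,5S,7Z,11Z)-3,7,11-trimethyl-5-[(triisopropylsilyl)oxy]-1-oxacyclotrideca-3,7,11-triene (8S in target numbering)
Conditions: NaH, Bu4NI (cat.), THF, 0.002 M (slow addition), rt to 50 °C
Reagents that add atoms: none
Why: Intramolecular Williamson etherification at high dilution: the primary O12 alkoxide displaces the primary allylic chloride at C6 by SN2 (the SN2′ terminus C4 is fully substituted). The thirteen-membered ring is nearly strain-free and the bulky silyl group stays on O8.

Step 14
Reactants: 21 (3Z,5S,7Z,11Z)-3,7,11-trimethyl-5-[(triisopropylsilyl)oxy]-1-oxacyclotrideca-3,7,11-triene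
Product: 24 (1S,2Z,6Z,9S,10S)-3,7-dimethyl-10-(prop-1-en-2-yl)-9-[(triisopropylsilyl)oxy]cyclodeca-2,6-dien-1-ol (6S,7S,8S in target numbering), via C6-lithiated ether 22 (not isolated), via lithium alkoxide 23 (not isolated)
Conditions: n-BuLi, THF–hexane, −78 to −25 °C; then H2O
Reagents that add atoms: none
Why: n-BuLi removes an allylic α-oxy proton at C6 to give 22; the carbanion, conjugated with C4=C5, attacks C7 of the O–C12–C11=C7 allyl unit through a five-membered envelope transition state in a concerted suprafacial [2,3]-sigmatropic shift, so C6–C7 forms as O–C12 breaks and C11=C12 becomes exocyclic (alkoxide 23). The closest known reaction type is the [2,3]-Wittig ring contraction of macrocyclic diallylic ethers to ten-membered carbocycles. The ten-membered ring is closed transannularly: bond formation across the thirteen-membered ring divides it into the carbocycle and the expelled three-atom bridge, so no separate medium-ring cyclisation is needed. C6 against C7: with the Z geometry of C7=C11 and the C5 vinyl group exo on the envelope (away from the C11 methyl), hydroxyl and isopropenyl emerge cis on the ring. C7 against C8: allylic 1,3-strain with C12 holds H8 in the olefin plane and the carbanion adds anti to the C8–O bond, the bulky silyloxy group lying on the outer face of the forming bicycle; this puts the new bond trans to O8 and, from (8S)-21, gives C6 and C7 in the configuration of the target. The step needs lithiation at C6 and not at C12: the silyloxy group held cis to C12 by the Z olefin shields the C12 hydrogens, and low temperature and short contact are used because a C12 anion could expel the silanolate. The [1,2] shift is disfavoured at these temperatures, and the Z olefins, fixed beforehand, are not at risk.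

Step 15
Reactants: 24 (1S,2Z,6Z,9S,10S)-3,7-dimethyl-10-(prop-1-en-2-yl)-9-[(triisopropylsilyl)oxy]cyclodeca-2,6-dien-1-ol
Product: 25 (1S,2Z,6Z,9S,10S)-3,7-dimethyl-10-(propan-2-yl)-9-[(triisopropylsilyl)oxy]cyclodeca-2,6-dien-1-ol
Conditions: H2 (1 atm), RhCl(PPh3)3 (10 mol %), benzene, rt
Reagents that add atoms: none
Why: Homogeneous hydrogenation with RhCl(PPh3)3 reduces the 1,1-disubstituted olefin much faster than the trisubstituted ring olefins; it is done before any alkoxide is regenerated at O6, which removes the oxy-Cope array.

Step 16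
Reactants: 25 (1S,2Z,6Z,9S,10S)-3,7-dimethyl-10-(propan-2-yl)-9-[(triisopropylsilyl)oxy]cyclodeca-2,6-dien-1-ol
Product: 26 C6 4-methoxybenzyl ether of 25 (6S,7S,8S in target numbering)
Conditions: NaH, 4-methoxybenzyl chloride, Bu4NI (cat.), THF–DMF, 0 °C to rt
Reagents that add atoms: 4-methoxybenzyl chloride, COc1ccc(CCl)cc1
Why: Williamson etherification of the C6 alkoxide; the ether is stable to fluoride and to the esterification, and is later removed without acid or base.

Step 17
Reactants: 26 C6 4-methoxybenzyl ether of 25
Product: 27 (1(10)Z,4Z)-7-isopropyl-6-[(4-methoxybenzyl)oxy]-4,10-dimethylcyclodeca-1(10),4-dien-8-ol (6S,7R,8S in target numbering; C8 hydroxyl trans to the C7 isopropyl group)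
Conditions: Bu4NF, THF, rt to 40 °C
Reagents that add atoms: none
Why: Fluoride cleaves the silyl ether; the benzyl-type ether and the olefins are inert.

Step 18
Reactants: 27 (1(10)Z,4Z)-7-isopropyl-6-[(4-methoxybenzyl)oxy]-4,10-dimethylcyclodeca-1(10),4-dien-8-ol; 28 3,4,5-trimethoxybenzoic acid
Product: 29 C6 4-methoxybenzyl ether of the dienol ester 30 (6S,7R,8R in target numbering; ester cis to the C7 isopropyl group)
Conditions: PPh3, i-PrO2CN=NCO2i-Pr, toluene, 0 °C to rt
Reagents that add atoms: none
Why: Mitsunobu esterification: the alkoxyphosphonium ion at C8 is displaced by the carboxylate with inversion (SN2), turning (8S) into the (8R) ester cis to the isopropyl group. The carbinol, trans to a neighbouring isopropyl-bearing carbon, is of the menthol type, for which this inversion is known.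

Step 19
Reactants: 29 C6 4-methoxybenzyl ether of the dienol ester 30
Product: 30 (1(10)Z,4Z)-6-hydroxy-7-isopropyl-4,10-dimethylcyclodeca-1(10),4-dien-8-yl 3,4,5-trimethoxybenzoate (6S,7S,8R in target numbering)
Conditions: DDQ, CH2Cl2–pH 7 buffer, 0 °C
Reagents that add atoms: none
Why: Oxidative removal of the 4-methoxybenzyl ether under neutral conditions; the aryl ester neither cleaves nor migrates to O6 and the olefins are untouched.

Step 20
Reactants: 30 (1(10)Z,4Z)-6-hydroxy-7-isopropyl-4,10-dimethylcyclodeca-1(10),4-dien-8-yl 3,4,5-trimethoxybenzoate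
Product: 31 (1(10)Z)-4,5-epoxy-6-hydroxy-7-isopropyl-4,10-dimethylcyclodec-1(10)-en-8-yl 3,4,5-trimethoxybenzoate (4R,5S,6R,7S,8R), the target
Conditions: VO(acac)2 (5 mol %), t-BuOOH, CH2Cl2, 0 °C to rt
Reagents that add atoms: tert-butyl hydroperoxide, CC(C)(C)OO
Why: Vanadium-catalysed hydroxyl-directed epoxidation: the peroxide bound to the vanadium alkoxide of O6 reaches only the allylic olefin C4=C5, so C1=C10 stays. With H6 in the olefin plane (allylic 1,3-strain with C3) the hydroxyl sits on the outer face of C4=C5 and oxygen is delivered there, which should give the threo (4R,5S) epoxy alcohol; the Z geometry fixes the cis oxirane.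

Compound list

1 | 4-methylanisole | COc1ccc(C)cc1 | starting material
2 | 1-methoxy-4-methylcyclohexa-1,4-diene | COC1=CCC(C)=CC1 | intermediate
3 | methyl (3Z)-6-hydroperoxy-6-methoxy-4-methylhex-3-enoate | COC(=O)C/C=C(C)\CC(OC)OO | intermediate
4 | methyl (3Z)-4-methyl-6-oxohex-3-enoate | COC(=O)C/C=C(C)\CC=O | intermediate
5 | prop-2-yn-1-ol | C#CCO | starting material
6 | bromomagnesium (2Z)-3-(bromomagnesio)-2-methylprop-2-en-1-olate | Br[Mg]OC/C(C)=C\[Mg]Br | intermediate
7 | (2Z)-3-iodo-2-methylprop-2-en-1-ol | OC/C(C)=C\I | intermediate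
8 | (Z)-1-iodo-3-[(4-methoxybenzyl)oxy]-2-methylprop-1-ene | COc1ccc(COC/C(C)=C\I)cc1 | intermediate
9 | methyl (3Z,6S,7Z)-6-hydroxy-9-[(4-methoxybenzyl)oxy]-4,8-dimethylnona-3,7-dienoate | COC(=O)C/C=C(C)\C[C@H](O)/C=C(C)\COCc1ccc(OC)cc1 | intermediate
10 | methyl (3Z,6S,7Z)-9-[(4-methoxybenzyl)oxy]-4,8-dimethyl-6-[(triisopropylsilyl)oxy]nona-3,7-dienoate | COC(=O)C/C=C(C)\C[C@H](O[Si](C(C)C)(C(C)C)C(C)C)/C=C(C)\COCc1ccc(OC)cc1 | intermediate
11 | (3Z,6S,7Z)-9-[(4-methoxybenzyl)oxy]-4,8-dimethyl-6-[(triisopropylsilyl)oxy]nona-3,7-dien-1-ol | OCC/C=C(C)\C[C@H](O[Si](C(C)C)(C(C)C)C(C)C)/C=C(C)\COCc1ccc(OC)cc1 | intermediate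
12 | (3Z,6S,7Z)-1-iodo-9-[(4-methoxybenzyl)oxy]-4,8-dimethyl-6-[(triisopropylsilyl)oxy]nona-3,7-diene | ICC/C=C(C)\C[C@H](O[Si](C(C)C)(C(C)C)C(C)C)/C=C(C)\COCc1ccc(OC)cc1 | intermediate
13 | but-2-yn-1-ol | CC#CCO | starting material
14 | sodium cyclic (Z)-alkenyl(alkoxy)bis(2-methoxyethoxy)alanate from 13 (aluminium on C4, ring through O6) | [Na+].COCCO[Al-]1(OCCOC)OCC=C1C | intermediate
15 | (2Z)-3-iodobut-2-en-1-ol | OC/C=C(C)\I | intermediate
16 | primary alkyllithium from 12 (lithium on C3) | [Li]CC/C=C(C)\C[C@H](O[Si](C(C)C)(C(C)C)C(C)C)/C=C(C)\COCc1ccc(OC)cc1 | intermediate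
17 | lithium B-alkyl-B-methoxy-9-borabicyclo[3.3.1]nonane ate complex from 16 | [Li+].CO[B-]1(CC/C=C(C)\C[C@H](O[Si](C(C)C)(C(C)C)C(C)C)/C=C(C)\COCc3ccc(OC)cc3)C2CCCC1CCC2 | intermediate
18 | (2Z,6Z,9S,10Z)-12-[(4-methoxybenzyl)oxy]-3,7,11-trimethyl-9-[(triisopropylsilyl)oxy]dodeca-2,6,10-trien-1-ol | OC/C=C(C)\CC/C=C(C)\C[C@H](O[Si](C(C)C)(C(C)C)C(C)C)/C=C(C)\COCc1ccc(OC)cc1 | intermediate
19 | (2Z,6Z,9S,10Z)-1-chloro-12-[(4-methoxybenzyl)oxy]-3,7,11-trimethyl-9-[(triisopropylsilyl)oxy]dodeca-2,6,10-triene | ClC/C=C(C)\CC/C=C(C)\C[C@H](O[Si](C(C)C)(C(C)C)C(C)C)/C=C(C)\COCc1ccc(OC)cc1 | intermediate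
20 | (2Z,4S,6Z,10Z)-12-chloro-2,6,10-trimethyl-4-[(triisopropylsilyl)oxy]dodeca-2,6,10-trien-1-ol | ClC/C=C(C)\CC/C=C(C)\C[C@H](O[Si](C(C)C)(C(C)C)C(C)C)/C=C(C)\CO | intermediate
21 | (3Z,5S,7Z,11Z)-3,7,11-trimethyl-5-[(triisopropylsilyl)oxy]-1-oxacyclotrideca-3,7,11-triene (precursor of the key step) | O1C/C(C)=C\[C@@H](O[Si](C(C)C)(C(C)C)C(C)C)C/C(C)=C\CC/C(C)=C\C1 | intermediate
22 | C6-lithiated derivative of 21 (lithium on the ether carbon next to C5) | O1C/C(C)=C\[C@@H](O[Si](C(C)C)(C(C)C)C(C)C)C/C(C)=C\CC/C(C)=C\C1[Li] | intermediate
23 | lithium alkoxide of 24 | CC(C)[Si](C(C)C)(C(C)C)O[C@H]1C/C(C)=C\CC/C(C)=C\[C@H](O[Li])[C@@H]1C(C)=C | intermediate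
24 | (1S,2Z,6Z,9S,10S)-3,7-dimethyl-10-(prop-1-en-2-yl)-9-[(triisopropylsilyl)oxy]cyclodeca-2,6-dien-1-ol (product of the key step) | CC(C)[Si](C(C)C)(C(C)C)O[C@H]1C/C(C)=C\CC/C(C)=C\[C@H](O)[C@@H]1C(C)=C | intermediate
25 | (1S,2Z,6Z,9S,10S)-3,7-dimethyl-10-(propan-2-yl)-9-[(triisopropylsilyl)oxy]cyclodeca-2,6-dien-1-ol | CC(C)[Si](C(C)C)(C(C)C)O[C@H]1C/C(C)=C\CC/C(C)=C\[C@H](O)[C@@H]1C(C)C | intermediate
26 | C6 4-methoxybenzyl ether of 25 | CC(C)[Si](C(C)C)(C(C)C)O[C@H]1C/C(C)=C\CC/C(C)=C\[C@H](OCc2ccc(OC)cc2)[C@@H]1C(C)C | intermediate
27 | (1(10)Z,4Z)-7-isopropyl-6-[(4-methoxybenzyl)oxy]-4,10-dimethylcyclodeca-1(10),4-dien-8-ol, 6S,7R,8S (target numbering) | O[C@H]1C/C(C)=C\CC/C(C)=C\[C@H](OCc2ccc(OC)cc2)[C@@H]1C(C)C | intermediate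
28 | 3,4,5-trimethoxybenzoic acid | COc1cc(C(=O)O)cc(OC)c1OC | starting material
29 | C6 4-methoxybenzyl ether of 30, 6S,7R,8R (target numbering) | COc1cc(C(=O)O[C@@H]2C/C(C)=C\CC/C(C)=C\[C@H](OCc3ccc(OC)cc3)[C@@H]2C(C)C)cc(OC)c1OC | intermediate
30 | (1(10)Z,4Z)-6-hydroxy-7-isopropyl-4,10-dimethylcyclodeca-1(10),4-dien-8-yl 3,4,5-trimethoxybenzoate, 6S,7S,8R (target numbering) | COc1cc(C(=O)O[C@@H]2C/C(C)=C\CC/C(C)=C\[C@H](O)[C@@H]2C(C)C)cc(OC)c1OC | intermediate
31 | (1(10)Z)-4,5-epoxy-6-hydroxy-7-isopropyl-4,10-dimethylcyclodec-1(10)-en-8-yl 3,4,5-trimethoxybenzoate, 4R,5S,6R,7S,8R | COc1cc(C(=O)O[C@@H]2C/C(C)=C\CC[C@@]3(C)O[C@H]3[C@H](O)[C@@H]2C(C)C)cc(OC)c1OC | target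

Total step count: 20. Longest linear sequence: 17 steps (from 1 through steps 1, 2, 5–8 and 10–20).

Least certain steps

Step 14 (key step). Three things may go wrong:
- lithiation at C12 instead of C6, after which the C12–C11–C7 anion expels the silanolate or shifts onto C4;
- a competing [1,2] shift;
- attack on the other face of C7, if ring strain overrides the anti-to-oxygen preference.

The fallback forms the same C6–C7 bond without a carbanion, by Lewis-acid-promoted intramolecular allylstannane addition; it sets out from 18 and returns at 24. The C6 hydroxyl of 18 is silylated (t-BuMe2SiCl, imidazole) to the C6 tert-butyldimethylsilyl ether F1. DDQ frees O12 to give the C12 alcohol F2. MeSO2Cl/LiCl gives the C12 allylic chloride F3, and Bu3SnLi displaces the chloride to give the C12 tributylstannane F4. Bu4NF at 0 °C removes only the primary silyl group to give the C6 alcohol F5, and Dess–Martin periodinane with NaHCO3 gives the Z enal F6. BF3·OEt2 in CH2Cl2 at −78 °C under high dilution should then let C7 attack the C6 aldehyde through an open, syn-selective transition state, anti to the silyloxy group, giving 24.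

Step 20. The likely failure is poor facial selectivity. In a medium ring the vanadium alkoxide may react through a conformer with the hydroxyl turned toward the olefin plane, as happens in eight- and nine-membered Z cycloalkenols, and then oxygen would be delivered cis to O6. The fallback changes the delivering species and the reacting conformer: hydrogen-bond-directed peracid epoxidation of 30 (3-chloroperbenzoic acid, NaHCO3, CH2Cl2, −20 °C). This needs a large O–C–C=C dihedral and so attacks the outer face of the conformer with H6 in the olefin plane, going directly from 30 to 31. Its price is competing epoxidation of C1=C10, to be met by partial conversion and recycling of 30.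

Step 18. The likely failure is slow substitution at the hindered C8 carbinol, so that elimination toward C9 (a conjugated diene) or acylation with retention through an acyloxyphosphonium ion takes over. The fallback replaces substitution by oxidation and reduction; it sets out from 27 and returns at 29. Dess–Martin periodinane (NaHCO3) gives the C8 ketone F7. LiBH(s-Bu)3 in THF at −78 °C should add hydride from the ring face away from the neighbouring isopropyl group to give the (8R) C8 alcohol F8. Commercial 3,4,5-trimethoxybenzoyl chloride with Et3N and 4-(dimethylamino)pyridine then gives 29.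

## Further compounds

F1 | step 14 | C6 tert-butyldimethylsilyl ether of 18 | CC(C)(C)[Si](C)(C)OC/C=C(C)\CC/C=C(C)\C[C@H](O[Si](C(C)C)(C(C)C)C(C)C)/C=C(C)\COCc1ccc(OC)cc1
F2 | step 14 | C12 alcohol from F1 (C6 silyl ether retained) | CC(C)(C)[Si](C)(C)OC/C=C(C)\CC/C=C(C)\C[C@H](O[Si](C(C)C)(C(C)C)C(C)C)/C=C(C)\CO
F3 | step 14 | C12 allylic chloride from F2 | CC(C)(C)[Si](C)(C)OC/C=C(C)\CC/C=C(C)\C[C@H](O[Si](C(C)C)(C(C)C)C(C)C)/C=C(C)\CCl
F4 | step 14 | C12 tributylstannane from F3 | CC(C)(C)[Si](C)(C)OC/C=C(C)\CC/C=C(C)\C[C@H](O[Si](C(C)C)(C(C)C)C(C)C)/C=C(C)\C[Sn](CCCC)(CCCC)CCCC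
F5 | step 14 | C6 alcohol with C12 tributylstannyl group | OC/C=C(C)\CC/C=C(C)\C[C@H](O[Si](C(C)C)(C(C)C)C(C)C)/C=C(C)\C[Sn](CCCC)(CCCC)CCCC
F6 | step 14 | C6 Z enal with C12 tributylstannyl group | O=C/C=C(C)\CC/C=C(C)\C[C@H](O[Si](C(C)C)(C(C)C)C(C)C)/C=C(C)\C[Sn](CCCC)(CCCC)CCCC
F7 | step 18 | C8 ketone from 27 | O=C1C/C(C)=C\CC/C(C)=C\[C@H](OCc2ccc(OC)cc2)[C@@H]1C(C)C
F8 | step 18 | (8R) C8 alcohol, epimer of 27 at C8 | O[C@@H]1C/C(C)=C\CC/C(C)=C\[C@H](OCc2ccc(OC)cc2)[C@@H]1C(C)C
F0 | step 20 | none | none
A1 | alternative 1 | open-chain C5 aldehyde with C4 diphenylsulfonium triflate, C6 4-methoxybenzyl ether, C7 isopropyl, C8 3,4,5-trimethoxybenzoate | O=C[C@H](OCc1ccc(OC)cc1)[C@H](C(C)C)[C@H](OC(=O)c1cc(OC)c(OC)c(OC)c1)C/C(C)=C\CCC(C)[S+](c1ccccc1)c1ccccc1.[O-]S(=O)(=O)C(F)(F)F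
A2 | alternative 1 | C6 4-methoxybenzyl ether of 31 | COc1cc(C(=O)O[C@@H]2C/C(C)=C\CC[C@@]3(C)O[C@H]3[C@H](OCc4ccc(OC)cc4)[C@@H]2C(C)C)cc(OC)c1OC
A3 | alternative 2 | open-chain C6 aldehyde with C5 Z alkenyl iodide, C7 isopropyl, C8 3,4,5-trimethoxybenzoate | I/C=C(C)\CC/C=C(C)\C[C@@H](OC(=O)c1cc(OC)c(OC)c(OC)c1)[C@@H](C(C)C)C=O
A4 | alternative 2 | ten-membered Z,Z-dienol ester, the same compound as 30 | COc1cc(C(=O)O[C@@H]2C/C(C)=C\CC/C(C)=C\[C@H](O)[C@@H]2C(C)C)cc(OC)c1OC
A5 | alternative 3 | open-chain C8 aldehyde with C12 tributylstannyl group and C6 tert-butyldimethylsilyl ether | O=CC/C(C)=C\CC/C(C)=C\[C@H](O[Si](C)(C)C(C)(C)C)C=C(C)C[Sn](CCCC)(CCCC)CCCC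
A6 | alternative 3 | ten-membered Z,Z-dienol with C8 hydroxyl, C7 isopropenyl, C6 tert-butyldimethylsilyl ether | O[C@@H]1C/C(C)=C\CC/C(C)=C\[C@H](O[Si](C)(C)C(C)(C)C)[C@@H]1C(C)=C
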